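**Plan**

- Cuts (retrosynthesis): first the C3–O tiglate and the C11–O aryl ether; then the transannular C5–C10 bond, which reduces the decalin to a ten-membered ring; then C3–C4 (opening that ring) and C9–C10 (separating a geraniol-derived piece, C4–C9 with C11 and the methyls, from a pentynol-derived piece, C10 and C1–C3).
- Enabling feature: C1–C10 form the periphery of rings A and B and C5–C10 is the only bond crossing it, so a cyclodec-5-ene with a methylene on C10 is the decalin minus one bond and two hydrogen atoms; because C4 is quaternary, a cationic closure would leave a secondary C6 cation, hence a radical closure.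
- Forward order: C9–C10 by copper-catalysed opening of (2R,3R)-epoxygeraniol with an alkenyl Grignard reagent; the ten-membered ring by CrCl2-mediated allylation at C3–C4; rings A and B together in step 13, when hydrogen-atom transfer to the methylene triggers C5–C10 bond formation across the ring.
- Stereochemistry: C8 and C9 from Sharpless epoxidation and invertive epoxide opening; C5 and C10 in the key step under the influence of C8 and C9; C3 last, by hydride reduction of a 3-ketone to the equatorial alcohol, which is why C3 passes through the key step as a ketone.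
- Endgame: Yamaguchi tigloylation of C3–OH, removal of both silyl ethers, Mitsunobu etherification of C11–OH with umbelliferone.

Key step: step 13

Remark: the target SMILES is read as (3R,5S,8R,9S,10R) in drimane numbering (trans-decalin; C3 ester oxygen equatorial and cis to the C10 methyl; C8 hydroxyl axial and cis to it; C9 CH2OAr arm axial and trans to it); drimane locants are used for all intermediates (C11 = CH2O on C9, C12 = methyl on C8, C13 and C14 = methyls on C4, C15 = methyl or methylene carbon on C10), "seco" marks bonds not yet formed, and TBS = tert-butyldimethylsilyl, PMB = 4-methoxybenzyl, dpm = dipivaloylmethanate.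

**Route**

Step 1
Reactants: 1 geraniol
Product: 2 (2R,3R)-2,3-epoxygeraniol
Conditions: Ti(OiPr)4 (5 mol%), D-(−)-diethyl tartrate (7 mol%), TBHP, 4 Å MS, CH2Cl2, −20 °C
Reagents that add atoms: tert-butyl hydroperoxide, CC(C)(C)OO
Why: Sharpless asymmetric epoxidation of an (E)-trisubstituted allylic alcohol, in which the titanium complex of D-(−)-tartrate delivers oxygen to the face that gives the (2R,3R)-epoxide and thereby fixes the future C8 (R) and, after inversion in step 4, the future C9, while the remote trisubstituted alkene, which has no directing hydroxyl, is left alone.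

Step 2
Reactants: 3 pent-4-yn-1-ol
Product: 4 4-bromopent-4-en-1-ol
Conditions: HBr (48% aq.), Et4NBr, CH2Cl2, 40 °C
Reagents that add atoms: hydrogen bromide, Br
Why: Markovnikov hydrobromination of a terminal alkyne under bromide-rich conditions places bromine on the internal carbon, the future C10, and turns the terminal carbon into the future exocyclic methylene without adding a second molecule of HBr.

Step 3
Reactants: 4 4-bromopent-4-en-1-ol
Product: 5 4-bromopent-4-en-1-yl 4-methoxybenzyl ether
Conditions: NaH, PMBCl, n-Bu4NI (cat.), THF, 0 → 25 °C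
Reagents that add atoms: 4-methoxybenzyl chloride, COc1ccc(CCl)cc1
Why: Williamson etherification protects the future C3 oxygen as a 4-methoxybenzyl ether that survives the Grignard, peracid and selenium steps and can later be removed oxidatively beside silyl ethers.

Step 4
Reactants: 5 4-bromopent-4-en-1-yl 4-methoxybenzyl ether; 2 (2R,3R)-2,3-epoxygeraniol
Product: 7 (8R,9S)-3-(PMB-oxy)-3,4:5,10-disecodrima-4,10(15)-diene-8,11-diol, via alkenylmagnesium bromide 6 (not isolated)
Conditions: 5, Mg, THF, 40 °C; then CuI (10 mol%), 2, THF, −30 → 0 °C
Reagents that add atoms: none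
Why: Copper-catalysed Grignard opening of a 2,3-epoxy alcohol, in which the alkenylcopper species attacks the secondary C2 of the trisubstituted epoxide (the other epoxide carbon is fully substituted) from the back side, so that the C9–C10 bond forms with inversion to set C9 (S) while C8 (R) keeps its C–O bond.

Step 5
Reactants: 7 (8R,9S)-diol
Product: 8 8,11-bis-O-TBS ether of 7
Conditions: TBSOTf (3 equiv), 2,6-lutidine, CH2Cl2, 0 → 25 °C
Reagents that add atoms: tert-butyldimethylsilyl triflate, CC(C)(C)[Si](C)(C)OS(=O)(=O)C(F)(F)F
Why: Silylation with a silyl triflate is reactive enough to cap the tertiary C8 hydroxyl together with the primary C11 hydroxyl, which keeps the C8 oxygen from opening the later epoxide or allylic chloride to a cyclic ether.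

Step 6
Reactants: 8 bis-TBS ether
Product: 9 4,5-epoxide of 8 (both C5 epimers)
Conditions: mCPBA (1.0 equiv), NaHCO3, CH2Cl2, −20 → 0 °C
Reagents that add atoms: 3-chloroperbenzoic acid, OOC(=O)c1cccc(Cl)c1
Why: Prilezhaev epoxidation is selective for the electron-rich trisubstituted alkene over the hindered 1,1-disubstituted methylene, and the uncontrolled new centre at C5 is of no consequence because it returns to sp2 in step 7.

Step 7
Reactants: 9 4,5-epoxide
Product: 12 (5E,8R,9S)-tertiary allylic alcohol (4-hydroxy with C5=C6), via hydroxy selenide 10 (not isolated), via selenoxide 11 (not isolated)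
Conditions: (PhSe)2, NaBH4, EtOH, 25 → 70 °C; then 30% H2O2, NaHCO3, THF, 0 → 25 °C
Reagents that add atoms: none
Why: Sharpless–Lauer conversion of an epoxide into an allylic alcohol, in which phenylselenolate opens the epoxide at the secondary C5 and the derived selenoxide can undergo syn elimination only towards C6 because C4 carries no hydrogen, which delivers the (E)-C5=C6 alkene and the tertiary C4 alcohol as one regioisomer.

Step 8
Reactants: 12 tertiary allylic alcohol
Product: 13 (5E,8R,9S)-3,4-diol (primary C3–OH and tertiary C4–OH)
Conditions: DDQ, CH2Cl2/pH 7 buffer, 0 °C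
Reagents that add atoms: none
Why: Oxidative cleavage of the 4-methoxybenzyl ether with DDQ proceeds under near-neutral conditions that leave both silyl ethers, the tertiary allylic alcohol and the two alkenes untouched.

Step 9
Reactants: 13 3,4-diol
Product: 14 (5E,8R,9S)-4-hydroxy C3 aldehyde
Conditions: Dess–Martin periodinane, NaHCO3, CH2Cl2, 0 → 25 °C
Reagents that add atoms: none
Why: Dess–Martin oxidation converts the primary C3 alcohol into the aldehyde, whereas the tertiary allylic alcohol has no carbinol hydrogen and cannot react.

Step 10
Reactants: 14 hydroxy aldehyde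
Product: 15 (8R,9S)-6-chloro C3 aldehyde with C4=C5 (C6 epimers)
Conditions: SOCl2, pyridine, Et2O, −20 → 0 °C; used without purification
Reagents that add atoms: thionyl chloride, O=S(Cl)Cl
Why: Chlorination of a tertiary allylic alcohol with thionyl chloride occurs with allylic transposition through the chlorosulfite (the linalool-to-geranyl chloride type of reaction), and because the secondary chloride shown and any tertiary regioisomer ionise to the same allyl unit, neither the position of chlorine nor the configuration at C6 matters for step 11.

Step 11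
Reactants: 15 allylic chloride aldehyde
Product: 17 (5E,8R,9S)-8,11-bis(TBS-oxy)-5,10-secodrima-5,10(15)-dien-3-ol (C3 epimers), via allylchromium dichloride 16 (not isolated)
Conditions: CrCl2 (8 equiv), THF, 25 °C, syringe-pump addition of 15, 0.003 M
Reagents that add atoms: none
Why: Intramolecular Nozaki–Hiyama allylation, a reaction type established for closing ten-membered carbocycles, in which the allylchromium 16 adds to the aldehyde through its γ-carbon (the gem-dimethyl terminus C4) in a chair transition state to form C3–C4 and the quaternary C4, the axial γ-methyl forcing the C7 arm on the α-carbon equatorial so that the new C5=C6 alkene is (E), while the C3 carbinol centre forms without reliable control and is erased in step 12.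

Step 12
Reactants: 17 cyclodecadienol
Product: 18 (5E,8R,9S)-8,11-bis(TBS-oxy)-5,10-secodrima-5,10(15)-dien-3-one
Conditions: Dess–Martin periodinane, NaHCO3, CH2Cl2, 25 °C
Reagents that add atoms: none
Why: Dess–Martin oxidation merges both C3 epimers into a single β,γ-unsaturated ketone that cannot slip into conjugation because C4 is quaternary.

Step 13
Reactants: 18 cyclodecadienone
Product: 21 (5S,8R,9S,10R)-8,11-bis(TBS-oxy)driman-3-one, via C10 radical 19 (not isolated), via C6 radical 20 (not isolated)
Conditions: Mn(dpm)3 (10 mol%), PhSiH3, TBHP, i-PrOH, 22 °C, 0.005 M, Ar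
Reagents that add atoms: none
Why: Proposed new method: the manganese hydride formed from Mn(dpm)3, PhSiH3 and TBHP transfers a hydrogen atom to the terminal carbon of the C10 methylene, which creates the C10 methyl group and the tertiary C10 radical 19; this radical adds across the ring to C5 of the (E)-C5=C6 alkene, and the unstabilised secondary C6 radical 20 is quenched by a second hydrogen-atom transfer, the reason for choosing a manganese hydrogenation system over an iron one that relies on reduction to an enolate. The closest known reaction types are hydrogen-atom-transfer hydrogenation and reductive cyclisation of 1,1-disubstituted alkenes onto unactivated alkenes and the transannular closure of (E)-cyclodec-5-enyl radicals and cations to trans-decalins, but their combination in a ten-membered ring has no precedent. One ring is closed, because the new bond divides the ten-membered ring into rings A and B: the closure is 6-exo-trig when counted through ring A (C10, C1 to C4, C5, with the radical left on exocyclic C6) and 6-endo when counted through ring B. C5 and C10 are set together, the (E)-alkene and a chair–chair transition state placing H5 anti to the new C10 methyl (trans fusion), while the face is chosen by the preset C8 and C9 centres, because the forming ring B chair keeps the C8 methyl equatorial and the C8 silyloxy group and the C9 CH2OTBS arm anti-diaxial, which avoids a syn-axial clash between the C8 and C10 methyl groups. The step needs hydrogen-atom transfer to the 1,1-disubstituted alkene only (the 1,2-disubstituted alkene reacts far more slowly), attack on C5 and not on C6 (C5 lies directly across the ring from C10 and leads to two chairs, C6 attack to a strained hydroazulene) and cyclisation ahead of premature reduction of 19 (high dilution keeps the hydride donor scarce). The C3 ketone, insulated from the alkene by the quaternary C4, and both silyl ethers should be inert under these conditions.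

Step 14
Reactants: 21 decalinone
Product: 22 (3R,5S,8R,9S,10R)-8,11-bis(TBS-oxy)driman-3-ol
Conditions: NaBH4, MeOH/THF, 0 °C
Reagents that add atoms: none
Why: Borohydride reduction of a 4,4-dimethyl-3-oxo-trans-decalin, in which hydride enters axially on the face opposite the axial C4 and C10 methyl groups (the course known for 3-oxo-triterpenoids) and so sets C3 (R) with the hydroxyl equatorial and cis to the C10 methyl.

Step 15
Reactants: 22 C3 alcohol; 23 tiglic acid
Product: 25 (3R,5S,8R,9S,10R)-8,11-bis(TBS-oxy)driman-3-yl tiglate, via mixed anhydride 24 (not isolated)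
Conditions: 23, 2,4,6-Cl3C6H2COCl, Et3N, THF, 25 °C; then 22, DMAP, toluene, 60 °C
Reagents that add atoms: none
Why: Yamaguchi esterification through the mixed anhydride 24 and its acylpyridinium ion acylates the hindered equatorial C3 alcohol with retention at C3 and without disturbing the (E)-geometry of the tigloyl group or the tertiary silyl ether.

Step 16
Reactants: 25 bis-silyl tiglate
Product: 26 (3R,5S,8R,9S,10R)-8,11-dihydroxydriman-3-yl tiglate
Conditions: HF·pyridine, THF/pyridine, 0 → 40 °C
Reagents that add atoms: none
Why: Fluoride-driven Si–O cleavage with buffered HF removes the primary and the tertiary silyl ether in one operation under conditions mild enough for the tiglate and for the tertiary C8 alcohol.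

Step 17
Reactants: 26 diol tiglate; 27 umbelliferone
Product: 28 target CNP0189964.3
Conditions: PPh3, DIAD, THF, 0 → 50 °C
Reagents that add atoms: none
Why: Mitsunobu etherification activates only the primary C11 hydroxyl as its oxyphosphonium ion, which the acidic 7-hydroxyl of umbelliferone displaces, the tertiary C8 hydroxyl being too hindered to react and held anti to C11 so that it cannot close an oxetane.

**Compound list**

1 | geraniol, (2E)-3,7-dimethylocta-2,6-dien-1-ol | CC(C)=CCC/C(C)=C/CO | starting material
2 | (2R,3R)-2,3-epoxygeraniol, [(2R,3R)-3-methyl-3-(4-methylpent-3-en-1-yl)oxiran-2-yl]methanol | CC(C)=CCC[C@@]1(C)O[C@@H]1CO | intermediate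
3 | pent-4-yn-1-ol | C#CCCCO | starting material
4 | 4-bromopent-4-en-1-ol | C=C(Br)CCCO | intermediate
5 | 1-{[(4-bromopent-4-en-1-yl)oxy]methyl}-4-methoxybenzene (PMB ether of 4) | C=C(Br)CCCOCc1ccc(OC)cc1 | intermediate
6 | {5-[(4-methoxybenzyl)oxy]pent-1-en-2-yl}magnesium bromide | C=C([Mg]Br)CCCOCc1ccc(OC)cc1 | intermediate
7 | (2S,3R)-2-{5-[(4-methoxybenzyl)oxy]pent-1-en-2-yl}-3,7-dimethyloct-6-ene-1,3-diol, i.e. (8R,9S)-3-(PMB-oxy)-3,4:5,10-disecodrima-4,10(15)-diene-8,11-diol | CC(C)=CCC[C@@](C)(O)[C@@H](C(=C)CCCOCc1ccc(OC)cc1)CO | intermediate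
8 | (8R,9S)-8,11-bis(TBS-oxy)-3-(PMB-oxy)-3,4:5,10-disecodrima-4,10(15)-diene | CC(C)=CCC[C@@](C)(O[Si](C)(C)C(C)(C)C)[C@@H](C(=C)CCCOCc1ccc(OC)cc1)CO[Si](C)(C)C(C)(C)C | intermediate
9 | (8R,9S)-4,5-epoxy-8,11-bis(TBS-oxy)-3-(PMB-oxy)-3,4:5,10-disecodrim-10(15)-ene, both C5 epimers | CC1(C)OC1CC[C@@](C)(O[Si](C)(C)C(C)(C)C)[C@@H](C(=C)CCCOCc1ccc(OC)cc1)CO[Si](C)(C)C(C)(C)C | intermediate
10 | hydroxy selenide: 9 opened to the 4-hydroxy-5-(phenylselanyl) compound | CC(C)(O)C([Se]c1ccccc1)CC[C@@](C)(O[Si](C)(C)C(C)(C)C)[C@@H](C(=C)CCCOCc1ccc(OC)cc1)CO[Si](C)(C)C(C)(C)C | intermediate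
11 | selenoxide of 10 | CC(C)(O)C([Se](=O)c1ccccc1)CC[C@@](C)(O[Si](C)(C)C(C)(C)C)[C@@H](C(=C)CCCOCc1ccc(OC)cc1)CO[Si](C)(C)C(C)(C)C | intermediate
12 | (5E,8R,9S)-8,11-bis(TBS-oxy)-3-(PMB-oxy)-3,4:5,10-disecodrima-5,10(15)-dien-4-ol | CC(C)(O)/C=C/C[C@@](C)(O[Si](C)(C)C(C)(C)C)[C@@H](C(=C)CCCOCc1ccc(OC)cc1)CO[Si](C)(C)C(C)(C)C | intermediate
13 | (5E,8R,9S)-8,11-bis(TBS-oxy)-3,4:5,10-disecodrima-5,10(15)-diene-3,4-diol | CC(C)(O)/C=C/C[C@@](C)(O[Si](C)(C)C(C)(C)C)[C@@H](C(=C)CCCO)CO[Si](C)(C)C(C)(C)C | intermediate
14 | (5E,8R,9S)-8,11-bis(TBS-oxy)-4-hydroxy-3,4:5,10-disecodrima-5,10(15)-dien-3-al | CC(C)(O)/C=C/C[C@@](C)(O[Si](C)(C)C(C)(C)C)[C@@H](C(=C)CCC=O)CO[Si](C)(C)C(C)(C)C | intermediate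
15 | (8R,9S)-8,11-bis(TBS-oxy)-6-chloro-3,4:5,10-disecodrima-4,10(15)-dien-3-al, C6 epimers | CC(C)=CC(Cl)C[C@@](C)(O[Si](C)(C)C(C)(C)C)[C@@H](C(=C)CCC=O)CO[Si](C)(C)C(C)(C)C | intermediate
16 | allylchromium dichloride derived from 15 (CrCl2 group on C6) | CC(C)=CC([Cr](Cl)Cl)C[C@@](C)(O[Si](C)(C)C(C)(C)C)[C@@H](C(=C)CCC=O)CO[Si](C)(C)C(C)(C)C | intermediate
17 | (5E,8R,9S)-8,11-bis(TBS-oxy)-5,10-secodrima-5,10(15)-dien-3-ol, C3 epimers (ten-membered ring C1–C10, methylene on C10) | C=C1CCC(O)C(C)(C)/C=C/C[C@@](C)(O[Si](C)(C)C(C)(C)C)[C@@H]1CO[Si](C)(C)C(C)(C)C | intermediate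
18 | (5E,8R,9S)-8,11-bis(TBS-oxy)-5,10-secodrima-5,10(15)-dien-3-one (key-step precursor) | C=C1CCC(=O)C(C)(C)/C=C/C[C@@](C)(O[Si](C)(C)C(C)(C)C)[C@@H]1CO[Si](C)(C)C(C)(C)C | intermediate
19 | tertiary C10 radical formed from 18 by hydrogen-atom addition to C15 | C[C]1CCC(=O)C(C)(C)/C=C/C[C@@](C)(O[Si](C)(C)C(C)(C)C)[C@@H]1CO[Si](C)(C)C(C)(C)C | intermediate
20 | secondary C6 radical of the cyclised trans-decalin | O=C1CC[C@]2(C)[C@H]([CH]C[C@@](C)(O[Si](C)(C)C(C)(C)C)[C@@H]2CO[Si](C)(C)C(C)(C)C)C1(C)C | intermediate
21 | (5S,8R,9S,10R)-8,11-bis(TBS-oxy)driman-3-one (key-step product) | O=C1CC[C@]2(C)[C@H](CC[C@@](C)(O[Si](C)(C)C(C)(C)C)[C@@H]2CO[Si](C)(C)C(C)(C)C)C1(C)C | intermediate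
22 | (3R,5S,8R,9S,10R)-8,11-bis(TBS-oxy)driman-3-ol | O[C@@H]1CC[C@]2(C)[C@H](CC[C@@](C)(O[Si](C)(C)C(C)(C)C)[C@@H]2CO[Si](C)(C)C(C)(C)C)C1(C)C | intermediate
23 | tiglic acid, (E)-2-methylbut-2-enoic acid | C/C=C(\C)C(=O)O | starting material
24 | (E)-2-methylbut-2-enoic 2,4,6-trichlorobenzoic anhydride | C/C=C(\C)C(=O)OC(=O)c1c(Cl)cc(Cl)cc1Cl | intermediate
25 | (3R,5S,8R,9S,10R)-8,11-bis(TBS-oxy)driman-3-yl (E)-2-methylbut-2-enoate | C/C=C(\C)C(=O)O[C@@H]1CC[C@]2(C)[C@H](CC[C@@](C)(O[Si](C)(C)C(C)(C)C)[C@@H]2CO[Si](C)(C)C(C)(C)C)C1(C)C | intermediate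
26 | (3R,5S,8R,9S,10R)-8,11-dihydroxydriman-3-yl (E)-2-methylbut-2-enoate | C/C=C(\C)C(=O)O[C@@H]1CC[C@]2(C)[C@H](CC[C@@](C)(O)[C@@H]2CO)C1(C)C | intermediate
27 | umbelliferone, 7-hydroxy-2H-chromen-2-one | Oc1ccc2ccc(=O)oc2c1 | starting material
28 | CNP0189964.3, 7-{[(3R,5S,8R,9S,10R)-8-hydroxy-3-[(E)-2-methylbut-2-enoyloxy]driman-11-yl]oxy}-2H-chromen-2-one | C/C=C(\C)C(=O)O[C@@H]1CC[C@]2(C)[C@H](CC[C@@](C)(O)[C@@H]2COc2ccc3ccc(=O)oc3c2)C1(C)C | target

**Step count and risks**

Total step count: 17. Longest linear sequence: 16 steps (steps 2 to 17, from pent-4-yn-1-ol); the geraniol branch adds step 1 before the union in step 4.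

Steps most likely to fail:

1. Step 13 (the key step; its reaction type is unprecedented). The C10 radical may be reduced before it crosses the ring (plain hydrogenation of the methylene), it may add to C6 instead of C5, the cyclised radical may not be quenched cleanly, or facial selectivity may be poor and give the C5,C10-diastereomeric trans-decalin. The fallback uses known chemistry, sets out from 18 and returns at 21: a thiol-mediated radical addition–cyclisation followed by desulfurisation. Heating 18 with thiophenol and AIBN in benzene should let the phenylthiyl radical add reversibly to the terminal carbon of the methylene; the resulting tertiary C10 radical closes onto C5 as before, and thiophenol, a fast hydrogen donor, quenches the C6 radical to give the 15-(phenylsulfanyl) decalinone F1. Raney Ni in ethanol then cleaves the C–S bond and turns the CH2SPh group into the C10 methyl of 21. Thiol–ene addition–cyclisation of dienes (transannular cases included) and Raney Ni desulfurisation are both established reactions. This fallback answers failures of initiation and quenching; it does not by itself correct a preference for C6 attack.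

2. Step 11. Intermolecular allylation (oligomer formation) may outrun ring closure, the allylchromium may be protonated, or the labile chloride 15 may decompose before it is reduced. The fallback sets out from 14, bypasses 15 and returns at 17. Palladium-catalysed borylation of the tertiary allylic alcohol of 14 with B2pin2 (Pd(MeCN)4(BF4)2 cat., DMSO/MeOH, high dilution) should give the allyl pinacolboronate F2 with boron on C6. This reagent is stable enough to wait for the unimolecular event and should close by intramolecular allylboration through a chair transition state at the same γ-carbon C4; aqueous work-up then releases 17, which rejoins the route at step 12.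

3. Step 17. Substitution at C11 may be too slow, because the oxyphosphonium carbon sits on C9 between two fully substituted carbons, so that the activated alcohol is lost to elimination or to alkylation of the hydrazide. The fallback sets out from 26 and returns at 28 and moves bond formation to the aryl carbon: palladium-catalysed C–O cross-coupling of the primary alcohol of 26 with commercial 7-bromocoumarin (Pd2(dba)3, the bulky biaryl phosphine RockPhos, Cs2CO3, toluene, 90 °C). No substitution at C11 is needed, the tertiary C8 hydroxyl should not couple, and no new compound arises on this path (F0).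

**Further compounds**

F1 | step 13 | 21 carrying a phenylsulfanyl group on C15, (5R,8R,9S)-8,11-bis(TBS-oxy)-15-(phenylsulfanyl)driman-3-one with the ring fusion of 21 | O=C1CC[C@]2(CSc3ccccc3)[C@H](CC[C@@](C)(O[Si](C)(C)C(C)(C)C)[C@@H]2CO[Si](C)(C)C(C)(C)C)C1(C)C
F2 | step 11 | (8R,9S)-8,11-bis(TBS-oxy)-6-(4,4,5,5-tetramethyl-1,3,2-dioxaborolan-2-yl)-3,4:5,10-disecodrima-4,10(15)-dien-3-al | CC(C)=CC(B1OC(C)(C)C(C)(C)O1)C[C@@](C)(O[Si](C)(C)C(C)(C)C)[C@@H](C(=C)CCC=O)CO[Si](C)(C)C(C)(C)C
F0 | step 17 | none | none
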